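**Plan**

1. Numbering used throughout: spiro C1; ring A = C1–C2(CH3)=C3–C4(OH)–C5(Br)–C6(CH3)2; ring B = C1–C7–C8–C9(CH3)=C10(Br)–C11.
2. Retrosynthetic cuts, in order: C4–O (inversion), C5–Br and C10–Br back to a spiro enedione; then C1–C2 (ring A); then C4–C3 (propynyl), C9–CH3 and C6–C1' of ring B (reverse prenylation of a vinylogous ester).
3. Forward: ring B is bought as 3-ethoxycyclohexenone, the C6 chain is attached and grown into a (Z)-β-iodoenone, ring A is closed by spirocyclisation, then ring B receives its vinyl bromide and ring A its bromohydrin.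
4. Enabling feature: spiro C1 carries sp2 C2 of ring A and lies β to C10 of ring B, so a C2 vinylpalladium can add to C1 of a ring B enone whose carbonyl carbon is C10.
5. Stereochemistry: C1 from the chiral bisphosphine on palladium; C5 from the substrate (equatorial bromide cis to C11, equilibrated); C4 from hydride delivery anti to the axial C6 methyl, then Mitsunobu inversion.

Key step: step 8

Remark: the sense of induction of the bisphosphine cannot be assigned in advance; (R)-BINAP is written, and its antipode is to be used if the first run delivers the (6S)-enedione.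

**Route**

Step 1
Reactants: 1 3-ethoxycyclohex-2-en-1-one; 2 (3-methylbut-2-en-1-yl)magnesium chloride (prenylmagnesium chloride, commercial THF solution)
Product: 4 dienone 3-(2-methylbut-3-en-2-yl)cyclohex-2-en-1-one, via tertiary carbinol 3 (not isolated)
Conditions: THF, −20 to 0 °C; then 1 M HCl, THF, 23 °C
Reagents that add atoms: water, O
Why: Stork–Danheiser sequence in which the allylic Grignard reagent adds 1,2 to the vinylogous ester through its tertiary γ-carbon (six-membered SE2' transition state, kept cold so that the adduct does not revert), and aqueous acid then hydrolyses the enol ether and dehydrates the carbinol to the transposed 3-substituted enone, leaving no stereocentre.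

Step 2
Reactants: 4 dienone 3-(2-methylbut-3-en-2-yl)cyclohex-2-en-1-one
Product: 6 racemic 6-methyl-3-(2-methylbut-3-en-2-yl)cyclohex-2-en-1-one, via lithium dienolate 5 (not isolated)
Conditions: LDA (LiN(i-Pr)2), THF, −78 °C; then MeI, −78 to −20 °C
Reagents that add atoms: iodomethane, CI
Why: Kinetic α'-deprotonation of the 3-substituted cyclohexenone gives the cross-conjugated lithium dienolate, and SN2 enolate alkylation places the future C9 methyl group; the racemic C9 centre is of no consequence because C9 later becomes sp2.

Step 3
Reactants: 6 racemic 6-methyl-3-(2-methylbut-3-en-2-yl)cyclohex-2-en-1-one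
Product: 8 diol 3-(4-hydroxy-2-methylbutan-2-yl)-6-methylcyclohex-2-en-1-ol (diastereomer mixture), via bis-borane adduct 7 (not isolated)
Conditions: 9-BBN (2.5 equiv), THF, 0 to 40 °C; then NaOH, H2O2, H2O, 0 to 23 °C
Reagents that add atoms: hydrogen peroxide, OO; 9-borabicyclo[3.3.1]nonane, B1C2CCCC1CCC2 (boron kept only in 7)
Why: Hydroboration–oxidation in which 9-BBN adds anti-Markovnikov to the terminal vinyl group and, as is usual for this borane, also reduces the enone carbonyl 1,2 while the hindered ring alkene is spared; alkaline peroxide then frees the diol, whose carbinol configuration is irrelevant because step 4 restores the ketone.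

Step 4
Reactants: 8 diol 3-(4-hydroxy-2-methylbutan-2-yl)-6-methylcyclohex-2-en-1-ol
Product: 9 keto aldehyde 3-methyl-3-(4-methyl-3-oxocyclohex-1-en-1-yl)butanal
Conditions: Dess–Martin periodinane (2.4 equiv), CH2Cl2, 0 to 23 °C
Reagents that add atoms: none
Why: Dess–Martin oxidation takes the primary alcohol to the aldehyde and the allylic alcohol back to the enone under neutral conditions, and the aldehyde cannot epimerise because its α-carbon is an unsubstituted CH2 next to the quaternary C6.

Step 5
Reactants: 9 keto aldehyde 3-methyl-3-(4-methyl-3-oxocyclohex-1-en-1-yl)butanal; 10 prop-1-yn-1-ylmagnesium bromide (commercial THF solution)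
Product: 11 propargylic alcohol 3-(4-hydroxy-2-methylhept-5-yn-2-yl)-6-methylcyclohex-2-en-1-one (diastereomer mixture)
Conditions: THF, −78 to −40 °C
Reagents that add atoms: none
Why: Grignard 1,2-addition in which the weakly basic alkynyl reagent attacks the unhindered aldehyde much faster than the conjugated, α-branched ring ketone at low temperature; the new carbinol centre is removed in step 6.

Step 6
Reactants: 11 propargylic alcohol 3-(4-hydroxy-2-methylhept-5-yn-2-yl)-6-methylcyclohex-2-en-1-one
Product: 12 ynone 6-methyl-3-(2-methyl-4-oxohept-5-yn-2-yl)cyclohex-2-en-1-one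
Conditions: Dess–Martin periodinane (1.3 equiv), CH2Cl2, 23 °C
Reagents that add atoms: none
Why: Dess–Martin oxidation of a propargylic alcohol gives the conjugated ynone without isomerising the alkyne or touching the ring enone.

Step 7
Reactants: 12 ynone 6-methyl-3-(2-methyl-4-oxohept-5-yn-2-yl)cyclohex-2-en-1-one
Product: 13 (Z)-β-iodoenone 3-[(5Z)-6-iodo-2-methyl-4-oxohept-5-en-2-yl]-6-methylcyclohex-2-en-1-one (racemic at C9)
Conditions: NaI, AcOH, 23 °C, dark
Reagents that add atoms: sodium iodide, [Na+].[I-]
Why: Conjugate hydroiodination in which iodide adds to the β-carbon of the activated ynone and the allenol is protonated anti to iodine, the kinetic course that gives the Z isomer, while the less electrophilic β,β-disubstituted ring enone forms at most a reversible adduct.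

Step 8
Reactants: 13 (Z)-β-iodoenone 3-[(5Z)-6-iodo-2-methyl-4-oxohept-5-en-2-yl]-6-methylcyclohex-2-en-1-one
Product: 14 spiro enedione (6R)-1,5,5,9-tetramethylspiro[5.5]undec-1-ene-3,8-dione (both C9 epimers)
Conditions: Pd(OAc)2 (10 mol %), (R)-BINAP (12 mol %), HCO2Na (2 equiv), DMF–MeOH 4:1, 60 °C
Reagents that add atoms: none
Why: Proposed new method: zerovalent palladium formed in situ from Pd(OAc)2 and the bisphosphine inserts into the C2–I bond with retention of the Z geometry, the β-acylvinyl divalent palladium species adds across C11=C1 of the tethered ring B enone by syn migratory insertion, and the C11 palladium enolate, which has no β-hydrogen because C1 is quaternary, is reduced by formate (loss of CO2) to the C10 ketone with return of zerovalent palladium. The closest known reaction type is the intramolecular reductive Heck (conjugate) cyclisation of aryl and vinyl halides onto enones, which forms quaternary carbons and is enantioselective with aryl halides and chiral bisphosphines; the enantioselective use of a vinyl iodide is the extension. Ring A closes in a 6-exo-trig mode, C2 bonding to C1 with C11 left outside the new ring. The only new stereocentre, spiro C1, is set by the chiral bisphosphine on palladium, which selects the enone face at C1; these faces differ strongly (sp2 C11 against sp3 C7), and the remote C9 methyl centre, present as both epimers, should not interfere. The step needs cyclisation to outrun direct formate reduction of the vinylpalladium and Z-to-E isomerisation: the Z geometry holds C4 and palladium cis, the gem-dimethyl group at C6 favours the folded chain, and the protic co-solvent helps iodide to leave so that both phosphorus atoms stay bound during insertion.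

Step 9
Reactants: 14 spiro enedione (6R)-1,5,5,9-tetramethylspiro[5.5]undec-1-ene-3,8-dione
Product: 16 bromo enone (6R)-8-bromo-1,5,5,9-tetramethylspiro[5.5]undeca-1,8-dien-3-one, via TBS hydrazone 15 (not isolated)
Conditions: 1,2-bis(tert-butyldimethylsilyl)hydrazine (1.05 equiv), Sc(OTf)3 (1 mol %), CH2Cl2, 0 to 23 °C; volatiles removed; then added to Br2 and 2-tert-butyl-1,1,3,3-tetramethylguanidine, CH2Cl2, 0 to 23 °C
Reagents that add atoms: bromine, BrBr; 1,2-bis(tert-butyldimethylsilyl)hydrazine, CC(C)(C)[Si](C)(C)NN[Si](C)(C)C(C)(C)C (atoms kept only in 15)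
Why: Carbonyl condensation followed by a Barton-type vinyl halide synthesis, in which the saturated C10 ketone condenses with the silyl hydrazine faster than the conjugated C4 ketone, and bromine with the guanidine base oxidises the hydrazone through the diazo compound to a bromocarbenium ion at C10 that loses the C9 proton to give the tetrasubstituted alkene in preference to a trisubstituted one beside the spiro carbon, so that both C9 epimers converge.

Step 10
Reactants: 16 bromo enone (6R)-8-bromo-1,5,5,9-tetramethylspiro[5.5]undeca-1,8-dien-3-one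
Product: 18 dibromo enone (4S,6S)-4,8-dibromo-1,5,5,9-tetramethylspiro[5.5]undeca-1,8-dien-3-one, via TMS dienol ether 17 (not isolated)
Conditions: LDA (LiN(i-Pr)2), TMSCl, THF, −78 °C; then NBS, −78 to 0 °C; then HBr (catalytic), AcOH, 23 °C
Reagents that add atoms: N-bromosuccinimide, O=C1CCC(=O)N1Br; chlorotrimethylsilane, C[Si](C)(C)Cl (silicon kept only in 17)
Why: Kinetic α'-deprotonation with in situ silylation gives the cross-conjugated 2-silyloxydiene, which NBS brominates at C5 (bromination of a silyl enol ether), and acid equilibration of this enolisable centre is expected to leave bromine equatorial on the half-chair in which the C2 methyl group leans over the flat C11–C10 arm and not over the C8 methylene, that is cis to C11 (5S in route numbering).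

Step 11
Reactants: 18 dibromo enone (4S,6S)-4,8-dibromo-1,5,5,9-tetramethylspiro[5.5]undeca-1,8-dien-3-one
Product: 19 cis-bromohydrin (3R,4S,6S)-4,8-dibromo-1,5,5,9-tetramethylspiro[5.5]undeca-1,8-dien-3-ol
Conditions: i-Bu2AlH (1.2 equiv), CH2Cl2, −78 °C
Reagents that add atoms: none
Why: 1,2-Reduction with a bulky aluminium hydride in which, with bromine equatorial, the axial C6 methyl group shields the carbonyl face on the side of the ring flap, so hydride should arrive from the opposite face and give the pseudoaxial alcohol cis to bromine (4R in route numbering), the vinyl and alkyl bromides being inert at this temperature.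

Step 12
Reactants: 19 cis-bromohydrin (3R,4S,6S)-4,8-dibromo-1,5,5,9-tetramethylspiro[5.5]undeca-1,8-dien-3-ol
Product: 20 ester (3S,4S,6S)-4,8-dibromo-1,5,5,9-tetramethylspiro[5.5]undeca-1,8-dien-3-yl 4-nitrobenzoate
Conditions: PPh3, DIAD, 4-nitrobenzoic acid, THF, 0 to 23 °C
Reagents that add atoms: 4-nitrobenzoic acid, O=C(O)c1ccc(cc1)[N+](=O)[O-]
Why: Mitsunobu reaction in which the allylic oxyphosphonium ion is displaced by the carboxylate in an SN2 step from the open face that hydride used, inverting C4 to the S configuration trans to bromine, while SN2' attack is blocked by the fully substituted C2.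

Step 13
Reactants: 20 ester (3S,4S,6S)-4,8-dibromo-1,5,5,9-tetramethylspiro[5.5]undeca-1,8-dien-3-yl 4-nitrobenzoate
Product: 21 target (3S,4S,6S)-4,8-dibromo-1,5,5,9-tetramethylspiro[5.5]undeca-1,8-dien-3-ol
Conditions: i-Bu2AlH (2.5 equiv), CH2Cl2, −78 °C
Reagents that add atoms: none
Why: Reductive ester cleavage with the aluminium hydride releases the alcohol as a non-nucleophilic aluminium alkoxide at low temperature, which avoids the epoxide closure that basic methanolysis of a trans-bromohydrin ester would invite and leaves all three stereocentres untouched.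

**Compound list**

1 | 3-ethoxycyclohex-2-en-1-one | CCOC1=CC(=O)CCC1 | starting material
2 | (3-methylbut-2-en-1-yl)magnesium chloride | CC(C)=CC[Mg]Cl | starting material
3 | 3-ethoxy-1-(2-methylbut-3-en-2-yl)cyclohex-2-en-1-ol (racemic) | CCOC1=CC(O)(CCC1)C(C)(C)C=C | intermediate (not isolated)
4 | 3-(2-methylbut-3-en-2-yl)cyclohex-2-en-1-one | C=CC(C)(C)C1=CC(=O)CCC1 | intermediate
5 | lithium 5-(2-methylbut-3-en-2-yl)cyclohexa-1,5-dien-1-olate | [Li]OC1=CCCC(C(C)(C)C=C)=C1 | intermediate (not isolated)
6 | 6-methyl-3-(2-methylbut-3-en-2-yl)cyclohex-2-en-1-one (racemic) | C=CC(C)(C)C1=CC(=O)C(C)CC1 | intermediate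
7 | bis(9-borabicyclo[3.3.1]nonan-9-yl) adduct of 6 (B–O at the ring carbinol, B–C at the chain terminus) | CC1CCC(=CC1OB1C2CCCC1CCC2)C(C)(C)CCB1C2CCCC1CCC2 | intermediate (not isolated)
8 | 3-(4-hydroxy-2-methylbutan-2-yl)-6-methylcyclohex-2-en-1-ol (diastereomer mixture) | CC1CCC(=CC1O)C(C)(C)CCO | intermediate
9 | 3-methyl-3-(4-methyl-3-oxocyclohex-1-en-1-yl)butanal (racemic) | CC1CCC(=CC1=O)C(C)(C)CC=O | intermediate
10 | prop-1-yn-1-ylmagnesium bromide | CC#C[Mg]Br | starting material
11 | 3-(4-hydroxy-2-methylhept-5-yn-2-yl)-6-methylcyclohex-2-en-1-one (diastereomer mixture) | CC#CC(O)CC(C)(C)C1=CC(=O)C(C)CC1 | intermediate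
12 | 6-methyl-3-(2-methyl-4-oxohept-5-yn-2-yl)cyclohex-2-en-1-one (racemic) | CC#CC(=O)CC(C)(C)C1=CC(=O)C(C)CC1 | intermediate
13 | 3-[(5Z)-6-iodo-2-methyl-4-oxohept-5-en-2-yl]-6-methylcyclohex-2-en-1-one (racemic at C9) | CC1CCC(=CC1=O)C(C)(C)CC(=O)/C=C(/C)I | intermediate (key-step precursor)
14 | (6R)-1,5,5,9-tetramethylspiro[5.5]undec-1-ene-3,8-dione (C9 epimers) | CC1=CC(=O)CC(C)(C)[C@]12CCC(C)C(=O)C2 | intermediate (key-step product)
15 | (6R)-8-[2-(tert-butyldimethylsilyl)hydrazinylidene]-1,5,5,9-tetramethylspiro[5.5]undec-1-en-3-one (C9 epimers) | CC1=CC(=O)CC(C)(C)[C@]12CCC(C)C(=NN[Si](C)(C)C(C)(C)C)C2 | intermediate (not isolated)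
16 | (6R)-8-bromo-1,5,5,9-tetramethylspiro[5.5]undeca-1,8-dien-3-one | CC1=CC(=O)CC(C)(C)[C@]12CCC(C)=C(Br)C2 | intermediate
17 | (6S)-8-bromo-1,5,5,9-tetramethyl-3-(trimethylsilyloxy)spiro[5.5]undeca-1,3,8-triene | CC1=CC(O[Si](C)(C)C)=CC(C)(C)[C@]12CCC(C)=C(Br)C2 | intermediate (not isolated)
18 | (4S,6S)-4,8-dibromo-1,5,5,9-tetramethylspiro[5.5]undeca-1,8-dien-3-one | CC1=CC(=O)[C@@H](Br)C(C)(C)[C@]12CCC(C)=C(Br)C2 | intermediate
19 | (3R,4S,6S)-4,8-dibromo-1,5,5,9-tetramethylspiro[5.5]undeca-1,8-dien-3-ol | CC1=C[C@@H](O)[C@@H](Br)C(C)(C)[C@]12CCC(C)=C(Br)C2 | intermediate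
20 | (3S,4S,6S)-4,8-dibromo-1,5,5,9-tetramethylspiro[5.5]undeca-1,8-dien-3-yl 4-nitrobenzoate | CC1=C[C@H](OC(=O)c3ccc(cc3)[N+](=O)[O-])[C@@H](Br)C(C)(C)[C@]12CCC(C)=C(Br)C2 | intermediate
21 | (3S,4S,6S)-4,8-dibromo-1,5,5,9-tetramethylspiro[5.5]undeca-1,8-dien-3-ol | CC1=C[C@H](O)[C@@H](Br)C(C)(C)[C@]12CCC(C)=C(Br)C2 | target

**Count**

Total steps: 13. Longest linear sequence: 13 steps (from 1).

**Steps most likely to fail**

Step 8 (proposed new method). The ligand may not distinguish the two enone faces well enough, formate may reduce the vinylpalladium before it cyclises, or the vinylpalladium may lose its Z geometry. The fallback sets out from 13 and gives up asymmetric induction. The same ring closure is run under established racemic reductive Heck conditions (Pd(OAc)2, PPh3, HCO2Na, DMF, 80 °C) to give racemic 1,5,5,9-tetramethylspiro[5.5]undec-1-ene-3,8-dione F1. The conditions of step 9 carry it through the racemic silyl hydrazone F2 to racemic 8-bromo-1,5,5,9-tetramethylspiro[5.5]undeca-1,8-dien-3-one F3. F3 has a single stereocentre and is resolved by preparative chromatography on a chiral stationary phase. The (6R)-enantiomer is 16, where the route is rejoined; the (6S)-enantiomer F4 is set aside.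

Step 9. The hydrazine may condense with both carbonyl groups, proton loss from the bromocarbenium ion may go toward C11, or bromine may attack ring A. The fallback sets out from 14 and comes back at 16 without a hydrazone. The ketone is deoxybrominated directly with the bromophosphonium reagent made from P(OPh)3 and Br2, with Et3N in CH2Cl2 from −60 °C to reflux. This is a known conversion of enolisable ketones into vinyl bromides: the more electrophilic saturated carbonyl oxygen is activated on phosphorus and HBr is lost under more equilibrating conditions that favour the more substituted alkene. It makes no new compound (F0).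

Step 10. Bromination may show poor facial selectivity, or the equilibrium at C5 may not favour the required epimer. The fallback sets out from 16 and replaces stereoselective bromination by separation with recycling. Bromination as in step 10 without the acid treatment gives 18 together with its C5 epimer, (4R,6S)-4,8-dibromo-1,5,5,9-tetramethylspiro[5.5]undeca-1,8-dien-3-one F5. Reduction of the mixture with i-Bu2AlH as in step 11 gives 19 and the diastereomeric cis-bromohydrin (3S,4R,6S)-4,8-dibromo-1,5,5,9-tetramethylspiro[5.5]undeca-1,8-dien-3-ol F6, which are separated by chromatography. F6 is re-oxidised with Dess–Martin periodinane to F5, which is re-equilibrated with HBr in AcOH and sent through the reduction again. The route is rejoined at 19.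

**Further compounds**

F1 | step 8 | 1,5,5,9-tetramethylspiro[5.5]undec-1-ene-3,8-dione (racemic, C9 epimers) | CC1=CC(=O)CC(C)(C)C12CCC(C)C(=O)C2
F2 | step 8 | 8-[2-(tert-butyldimethylsilyl)hydrazinylidene]-1,5,5,9-tetramethylspiro[5.5]undec-1-en-3-one (racemic) | CC1=CC(=O)CC(C)(C)C12CCC(C)C(=NN[Si](C)(C)C(C)(C)C)C2
F3 | step 8 | 8-bromo-1,5,5,9-tetramethylspiro[5.5]undeca-1,8-dien-3-one (racemic) | CC1=CC(=O)CC(C)(C)C12CCC(C)=C(Br)C2
F4 | step 8 | (6S)-8-bromo-1,5,5,9-tetramethylspiro[5.5]undeca-1,8-dien-3-one | CC1=CC(=O)CC(C)(C)[C@@]12CCC(C)=C(Br)C2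
F0 | step 9 | none | none
F5 | step 10 | (4R,6S)-4,8-dibromo-1,5,5,9-tetramethylspiro[5.5]undeca-1,8-dien-3-one | CC1=CC(=O)[C@H](Br)C(C)(C)[C@]12CCC(C)=C(Br)C2
F6 | step 10 | (3S,4R,6S)-4,8-dibromo-1,5,5,9-tetramethylspiro[5.5]undeca-1,8-dien-3-ol | CC1=C[C@H](O)[C@H](Br)C(C)(C)[C@]12CCC(C)=C(Br)C2
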